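**Retrosynthetic overview**

Enabling feature: the enol-ether oxygen on C10 of the dibenzo[b,f]oxepine (ring C) is bonded to the methyl-bearing quaternary carbon C3′, which is vicinal to the ring E oxygen on C2′ with a cis D/E fusion; C2′–O is in turn five atoms from C6′, which carries the second oxygen pair (C5′/C6′). With a C10 ketone this pattern is the retron of a skipped 2′,3′/5′,6′ bis-epoxide opened twice in the 6-endo sense.
Disconnections: oxetane C5′–O (Williamson closure with inversion, after Markovnikov hydration of an isopropenyl group) ⇒ rings D and E together, from an 11-alkyl-dibenzo[b,f]oxepin-10-one carrying a (2′R,3′S)-epoxide and a (5′R,6′R)-isopropenyl epoxide ⇒ C11–C1′ enolate alkylation.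
Fragments: the oxepinone from an Ullmann ether synthesis and Friedel–Crafts acylation; the bis-epoxy tosylate from neryl acetate (ene-chlorination, elimination, Sharpless and Shi epoxidations).
Ring order: A and B bought, C (step 2), D and E in one operation (step 13), oxetane F (step 17); the prenyl group enters by Stille coupling (step 15) only after the alkene hydration.

Key step: step 13

Remark: the target is taken as drawn, (2′R,3′R,5′S,6′R); C10/C11 are the oxygen-bearing and chain-bearing oxepine carbons, the chain is C1′ (on C11) to C8′, C3′ carries the methyl group and C7′ the two oxetane methyl groups.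

**Route**

Step 1
Reactants: 1 2-(2-bromo-4-methoxyphenyl)acetic acid; 2 3-methoxyphenol
Product: 3 2-[4-methoxy-2-(3-methoxyphenoxy)phenyl]acetic acid
Conditions: CuI (10 mol %), N,N-dimethylglycine (30 mol %), Cs2CO3, dioxane, 100 °C; then aq HCl
Reagents that add atoms: none
Why: Ullmann diaryl ether synthesis, in which the ortho CH2CO2− group assists copper insertion into the C–Br bond and the phenoxide of 2 is coupled; no stereocenter is formed.

Step 2
Reactants: 3 2-[4-methoxy-2-(3-methoxyphenoxy)phenyl]acetic acid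
Product: 4 3,7-dimethoxydibenzo[b,f]oxepin-10(11H)-one
Conditions: polyphosphoric acid, 90 °C
Reagents that add atoms: none
Why: intramolecular Friedel–Crafts acylation, which should occur on ring B para to its methoxy group and ortho to the ether oxygen, the only activated position that closes the seven-membered ring C without steric clash.

Step 3
Reactants: 4 3,7-dimethoxydibenzo[b,f]oxepin-10(11H)-one
Product: 5 2-bromo-3,7-dimethoxydibenzo[b,f]oxepin-10(11H)-one
Conditions: NBS (1.05 equiv), MeCN, 0 °C, dark
Reagents that add atoms: N-bromosuccinimide (O=C1CCC(=O)N1Br)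
Why: electrophilic aromatic bromination, which should select ring A (ring B is deactivated by the conjugated carbonyl) at C2, para to the ring oxygen and ortho to OMe, over the hindered C4 between the two oxygens.

Step 4
Reactants: 5 2-bromo-3,7-dimethoxydibenzo[b,f]oxepin-10(11H)-one
Product: 6 2-bromo-3,7-dihydroxydibenzo[b,f]oxepin-10(11H)-one
Conditions: BBr3, CH2Cl2, −78 °C → rt; then H2O
Reagents that add atoms: none
Why: Lewis acid O-demethylation of both aryl methyl ethers, placed here because no acid-sensitive group is present yet.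

Step 5
Reactants: 6 2-bromo-3,7-dihydroxydibenzo[b,f]oxepin-10(11H)-one
Product: 7 2-bromo-3,7-bis(triisopropylsilyloxy)dibenzo[b,f]oxepin-10(11H)-one
Conditions: i-Pr3SiCl, imidazole, DMF, 40 °C
Reagents that add atoms: chlorotri(propan-2-yl)silane (CC(C)[Si](Cl)(C(C)C)C(C)C)
Why: silylation of both phenols; the aryl TIPS ethers should survive NaH, CSA, the cobalt/silane hydration, the Stille coupling and the basic oxetane closure, and fall to fluoride at the end.

Step 6
Reactants: 8 neryl acetate, (2Z)-3,7-dimethylocta-2,6-dien-1-yl acetate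
Product: 9 (2Z)-6-chloro-3,7-dimethylocta-2,7-dien-1-yl acetate (racemic at C6)
Conditions: Ca(OCl)2, solid CO2, CH2Cl2/H2O, 0 °C
Reagents that add atoms: calcium hypochlorite ([Ca+2].[O-]Cl.[O-]Cl)
Why: ene-type chlorination by HOCl formed in situ, which should attack only the electron-rich 6,7-alkene (the 2,3-alkene is deactivated by the allylic acetate) and give the secondary allylic chloride with the double bond moved into an isopropenyl group.

Step 7
Reactants: 9 (2Z)-6-chloro-3,7-dimethylocta-2,7-dien-1-yl acetate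
Product: 10 (2Z,5E)-3,7-dimethylocta-2,5,7-trien-1-yl acetate
Conditions: LiBr, Li2CO3, DMF, 100 °C
Reagents that add atoms: none
Why: base-induced dehydrochlorination (E2, or allylic halide transposition followed by 1,4-elimination), which can only remove a C5 hydrogen and should give the conjugated (5E)-diene while the (2Z)-alkene is untouched.

Step 8
Reactants: 10 (2Z,5E)-3,7-dimethylocta-2,5,7-trien-1-yl acetate
Product: 11 (2Z,5E)-3,7-dimethylocta-2,5,7-trien-1-ol
Conditions: K2CO3 (cat.), MeOH, rt
Reagents that add atoms: none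
Why: base-catalysed transesterification of the acetate with methanol.

Step 9
Reactants: 11 (2Z,5E)-3,7-dimethylocta-2,5,7-trien-1-ol
Product: 12 [(2R,3S)-3-methyl-3-[(2E)-4-methylpenta-2,4-dien-1-yl]oxiran-2-yl]methanol
Conditions: Ti(OiPr)4 (10 mol %), D-(−)-diethyl tartrate (12 mol %), t-BuOOH, 4 Å MS, CH2Cl2, −20 °C
Reagents that add atoms: tert-butyl hydroperoxide (CC(C)(C)OO)
Why: Sharpless asymmetric epoxidation of the (Z)-allylic alcohol, in which the D-(−)-tartrate complex should deliver oxygen to the face that gives the (2R,3S)-epoxide; the diene has no directing hydroxyl and should not react.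

Step 10
Reactants: 12 [(2R,3S)-3-methyl-3-[(2E)-4-methylpenta-2,4-dien-1-yl]oxiran-2-yl]methanol
Product: 13 [(2R,3S)-3-methyl-3-{[(2R,3R)-3-(prop-1-en-2-yl)oxiran-2-yl]methyl}oxiran-2-yl]methanol
Conditions: D-fructose-derived Shi ketone (30 mol %), KHSO5 (Oxone), K2CO3, n-Bu4NHSO4, MeCN/CH2(OMe)2/aq Na2B4O7 buffer (pH 10.5), 0 °C
Reagents that add atoms: potassium peroxymonosulfate ([K+].[O-]S(=O)(=O)OO)
Why: Shi asymmetric epoxidation, in which the chiral dioxirane should epoxidise the trans-disubstituted alkene of the diene through the spiro transition state to the (R,R)-vinyl epoxide, the 1,1-disubstituted terminus being a poor substrate for this ketone.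

Step 11
Reactants: 13 [(2R,3S)-3-methyl-3-{[(2R,3R)-3-(prop-1-en-2-yl)oxiran-2-yl]methyl}oxiran-2-yl]methanol
Product: 14 [(2R,3S)-3-methyl-3-{[(2R,3R)-3-(prop-1-en-2-yl)oxiran-2-yl]methyl}oxiran-2-yl]methyl 4-methylbenzenesulfonate
Conditions: TsCl, Et3N, DMAP (cat.), CH2Cl2, 0 °C
Reagents that add atoms: 4-methylbenzenesulfonyl chloride (Cc1ccc(cc1)S(Cl)(=O)=O)
Why: sulfonylation of the primary alcohol, which turns C1′ into an SN2 electrophile without touching either epoxide.

Step 12
Reactants: 7 2-bromo-3,7-bis(triisopropylsilyloxy)dibenzo[b,f]oxepin-10(11H)-one; 14 bis-epoxy tosylate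
Product: 15 2-bromo-11-{[(2R,3S)-3-methyl-3-{[(2R,3R)-3-(prop-1-en-2-yl)oxiran-2-yl]methyl}oxiran-2-yl]methyl}-3,7-bis(triisopropylsilyloxy)dibenzo[b,f]oxepin-10(11H)-one (C11 epimers)
Conditions: NaH, THF/DMF (5:1), 0 °C; then 14, NaI (10 mol %), 0 °C → rt
Reagents that add atoms: none
Why: C-alkylation of the soft benzylic ketone enolate by SN2 at the primary carbon next to the epoxide; the new C11 stereocenter is of no consequence because C11 becomes sp2 again in step 13.

Step 13
Reactants: 15 11-(bis-epoxyalkyl) ketone (C11 epimers)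
Product: 17 (2′R,3′R,5′R,6′S)-ring D/E alcohol: rings D and E closed with 5′-OH and 6′-isopropenyl, via ring-D hydroxy enol ether 16 (not isolated)
Conditions: CSA (20 mol %), CH2Cl2, −40 → 0 °C; then Et3N
Reagents that add atoms: none
Why: CSA protonates the trisubstituted 2′,3′-epoxide and the C10 carbonyl oxygen attacks its tertiary carbon C3′ from the back (6-endo-tet, ring D); the oxocarbenium ion loses H-11 to give the conjugated enol ether 16, whose freed C2′ hydroxyl then opens the protonated vinyl epoxide at the allylic carbon C6′ from the back (6-endo-tet, ring E). The closest known reaction types are the acid-catalysed cyclisation of γ,δ-epoxy ketones through the carbonyl oxygen (bicyclic ketal and dihydropyran formation) and the 6-endo cyclisation of hydroxy epoxides that carry a π-donor on the distal carbon, here joined in one epoxide-opening cascade. C3′ (R) should be set by inversion of the (3′S) epoxide carbon from the Sharpless step and C6′ by inversion of the (6′R) epoxide carbon from the Shi step, while C2′ and C5′ keep their epoxide oxygens with retention, so the cis D/E fusion and the 2′,6′-cis, 5′,6′-trans pattern of ring E follow from two reagent-controlled epoxides. The step needs endo over exo opening twice, secured first by the cation-stabilising tertiary C3′ and then by the isopropenyl π-donor on C6′, and it needs ring D to close before ring E, which the substrate secures because the vinyl epoxide has no internal nucleophile until the C2′ hydroxyl is unmasked. Any strained 2,7-dioxabicyclo[2.2.1]heptane ketal formed by return of the C2′ hydroxyl to C10 should stay in acid equilibrium with 16 and be drained by the irreversible second opening.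

Step 14
Reactants: 17 ring D/E alcohol with 6′-isopropenyl group
Product: 18 (2′R,3′R,5′R,6′R)-diol: 6′-(2-hydroxypropan-2-yl), 5′-OH
Conditions: Co(acac)2 (20 mol %), PhSiH3, O2 (1 atm), THF/i-PrOH, rt
Reagents that add atoms: dioxygen (O=O)
Why: Mukaiyama hydration (cobalt hydride hydrogen-atom transfer, O2 trapping), which should hydrate the 1,1-disubstituted alkene in the Markovnikov sense; the tetrasubstituted enol ether is too hindered for hydrogen-atom transfer and no prenyl group is present yet.

Step 15
Reactants: 18 bromo diol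
Product: 19 2-(3-methylbut-2-en-1-yl) diol (bis-TIPS ether, 5′-OH and 7′-OH free)
Conditions: Pd(PPh3)4 (10 mol %), tributyl(3-methylbut-2-en-1-yl)stannane, DMF, 100 °C
Reagents that add atoms: tributyl(3-methylbut-2-en-1-yl)stannane (CCCC[Sn](CCCC)(CCCC)CC=C(C)C)
Why: Stille cross-coupling of the aryl bromide with the prenylstannane, which should give the linear prenyl arene and is placed after the hydration so that the prenyl alkene never meets the radical conditions.

Step 16
Reactants: 19 prenyl diol
Product: 20 (5′R)-5′-methanesulfonate of 19 (7′-OH free)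
Conditions: MsCl, Et3N, CH2Cl2, −20 °C
Reagents that add atoms: methanesulfonyl chloride (CS(Cl)(=O)=O)
Why: selective sulfonylation of the secondary C5′ hydroxyl; the tertiary C7′ hydroxyl should not react under these conditions.

Step 17
Reactants: 20 hydroxy mesylate
Product: 21 3,7-bis(triisopropylsilyl) ether of the target (oxetane closed, 5′S)
Conditions: NaH, THF, 0 °C → rt
Reagents that add atoms: none
Why: intramolecular Williamson etherification (4-exo-tet), in which the tertiary C7′ alkoxide should displace the C5′ mesylate with inversion and so set (5′S) and the cis-fused oxetane.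

Step 18
Reactants: 21 bis-TIPS ether
Product: 22 CNP0102779.1 (target)
Conditions: n-Bu4NF, THF, 0 °C; then aq NH4Cl
Reagents that add atoms: none
Why: fluoride cleavage of the two aryl silyl ethers under non-acidic conditions that should spare the enol ether, the oxetane and the prenyl group.

**Compound list**

1 | 2-(2-bromo-4-methoxyphenyl)acetic acid | COc1ccc(CC(=O)O)c(Br)c1 | starting material
2 | 3-methoxyphenol | COc1cccc(O)c1 | starting material
3 | 2-[4-methoxy-2-(3-methoxyphenoxy)phenyl]acetic acid | COc1ccc(CC(=O)O)c(Oc2cccc(OC)c2)c1 | intermediate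
4 | 3,7-dimethoxydibenzo[b,f]oxepin-10(11H)-one | O=C1Cc2ccc(OC)cc2Oc2cc(OC)ccc21 | intermediate
5 | 2-bromo-3,7-dimethoxydibenzo[b,f]oxepin-10(11H)-one | O=C1Cc2cc(Br)c(OC)cc2Oc2cc(OC)ccc21 | intermediate
6 | 2-bromo-3,7-dihydroxydibenzo[b,f]oxepin-10(11H)-one | O=C1Cc2cc(Br)c(O)cc2Oc2cc(O)ccc21 | intermediate
7 | 2-bromo-3,7-bis(triisopropylsilyloxy)dibenzo[b,f]oxepin-10(11H)-one | O=C1Cc2cc(Br)c(O[Si](C(C)C)(C(C)C)C(C)C)cc2Oc2cc(O[Si](C(C)C)(C(C)C)C(C)C)ccc21 | intermediate
8 | neryl acetate, (2Z)-3,7-dimethylocta-2,6-dien-1-yl acetate | CC(=O)OC/C=C(C)\CCC=C(C)C | starting material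
9 | (2Z)-6-chloro-3,7-dimethylocta-2,7-dien-1-yl acetate (racemic at C6) | CC(=O)OC/C=C(C)\CCC(Cl)C(C)=C | intermediate
10 | (2Z,5E)-3,7-dimethylocta-2,5,7-trien-1-yl acetate | CC(=O)OC/C=C(C)\C/C=C/C(C)=C | intermediate
11 | (2Z,5E)-3,7-dimethylocta-2,5,7-trien-1-ol | OC/C=C(C)\C/C=C/C(C)=C | intermediate
12 | [(2R,3S)-3-methyl-3-[(2E)-4-methylpenta-2,4-dien-1-yl]oxiran-2-yl]methanol | OC[C@H]1O[C@@]1(C)C/C=C/C(C)=C | intermediate
13 | [(2R,3S)-3-methyl-3-{[(2R,3R)-3-(prop-1-en-2-yl)oxiran-2-yl]methyl}oxiran-2-yl]methanol | OC[C@H]1O[C@@]1(C)C[C@H]2O[C@@H]2C(C)=C | intermediate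
14 | 4-methylbenzenesulfonate of 13 | Cc1ccc(cc1)S(=O)(=O)OC[C@H]1O[C@@]1(C)C[C@H]2O[C@@H]2C(C)=C | intermediate
15 | 2-bromo-11-{[(2R,3S)-3-methyl-3-{[(2R,3R)-3-(prop-1-en-2-yl)oxiran-2-yl]methyl}oxiran-2-yl]methyl}-3,7-bis(triisopropylsilyloxy)dibenzo[b,f]oxepin-10(11H)-one (C11 epimers) | O=C1C(C[C@H]3O[C@@]3(C)C[C@H]4O[C@@H]4C(C)=C)c2cc(Br)c(O[Si](C(C)C)(C(C)C)C(C)C)cc2Oc2cc(O[Si](C(C)C)(C(C)C)C(C)C)ccc21 | intermediate
16 | ring-D hydroxy enol ether: dihydropyran fused at C10=C11 with (2′R)-OH, (3′R)-methyl and the intact (5′R,6′R)-isopropenyl epoxide side chain on C3′ | Brc1cc2c(cc1O[Si](C(C)C)(C(C)C)C(C)C)Oc1cc(O[Si](C(C)C)(C(C)C)C(C)C)ccc1C1=C2C[C@@H](O)[C@@](C)(C[C@H]3O[C@@H]3C(C)=C)O1 | intermediate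
17 | (2′R,3′R,5′R,6′S)-ring D/E alcohol: rings D and E closed, 5′-OH, 6′-isopropenyl, aryl bromide, two TIPS ethers | Brc1cc2c(cc1O[Si](C(C)C)(C(C)C)C(C)C)Oc1cc(O[Si](C(C)C)(C(C)C)C(C)C)ccc1C1=C2C[C@H]2O[C@@H](C(C)=C)[C@@H](C[C@@]2(C)O1)O | intermediate
18 | (2′R,3′R,5′R,6′R)-diol: 6′-(2-hydroxypropan-2-yl), 5′-OH, aryl bromide | Brc1cc2c(cc1O[Si](C(C)C)(C(C)C)C(C)C)Oc1cc(O[Si](C(C)C)(C(C)C)C(C)C)ccc1C1=C2C[C@H]2O[C@@H](C(C)(C)O)[C@@H](C[C@@]2(C)O1)O | intermediate
19 | 2-(3-methylbut-2-en-1-yl) diol (prenyl in place of bromine in 18) | CC(C)=CCc1cc2c(cc1O[Si](C(C)C)(C(C)C)C(C)C)Oc1cc(O[Si](C(C)C)(C(C)C)C(C)C)ccc1C1=C2C[C@H]2O[C@@H](C(C)(C)O)[C@@H](C[C@@]2(C)O1)O | intermediate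
20 | (5′R)-5′-methanesulfonate of 19 | CC(C)=CCc1cc2c(cc1O[Si](C(C)C)(C(C)C)C(C)C)Oc1cc(O[Si](C(C)C)(C(C)C)C(C)C)ccc1C1=C2C[C@H]2O[C@@H](C(C)(C)O)[C@@H](C[C@@]2(C)O1)OS(C)(=O)=O | intermediate
21 | 3,7-bis(triisopropylsilyl) ether of the target, (2′R,3′R,5′S,6′R) | CC(C)=CCc1cc2c(cc1O[Si](C(C)C)(C(C)C)C(C)C)Oc1cc(O[Si](C(C)C)(C(C)C)C(C)C)ccc1C1=C2C[C@H]2O[C@@H]3[C@H](C[C@@]2(C)O1)OC3(C)C | intermediate
22 | CNP0102779.1, (2′R,3′R,5′S,6′R) | CC(C)=CCc1cc2c(cc1O)Oc1cc(O)ccc1C1=C2C[C@H]2O[C@@H]3[C@H](C[C@@]2(C)O1)OC3(C)C | target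

**Step count and risks**

Total step count: 18. Longest linear sequence: 13 steps (8 → 22, steps 6–18); the oxepinone branch (steps 1–5) joins at step 12.

Most likely to fail:

1. Step 13. The ordered endo,endo sequence may be lost: the freed C2′ hydroxyl can return to C10 (bicyclic ketal) and re-open toward the five-membered enol ether, or the vinyl epoxide can ionise before ring D has closed. Fallback, from 15 back to 17: the ketone should be converted with LiN(SiMe3)2 and Me3SiCl (THF, −78 °C) into the C10 trimethylsilyl enol ether F1. Catalytic Me3SiOTf (CH2Cl2, −78 °C) should then let the silyl enol ether oxygen open the 2′,3′-epoxide with transfer of the silyl group to the epoxide oxygen, and the resulting C2′ silyl ether should relay in the same way to the vinyl epoxide, so that no hydroxy oxocarbenium ion is ever present. The product would be the C5′ trimethylsilyl ether F2, and K2CO3 in MeOH should return it to 17.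

2. Step 17. Fragmentation of the tertiary alkoxide (loss of acetone with formation of a C5′=C6′ enol ether) or E2 elimination of the mesylate may outrun the slow 4-exo-tet substitution. Fallback, from 19 directly to 21: an intramolecular Mitsunobu etherification (PPh3, diisopropyl azodicarboxylate, toluene, 0 → 60 °C) should activate the secondary C5′ hydroxyl as its oxyphosphonium ion. The neutral tertiary hydroxyl would displace it with inversion, so that no free alkoxide is available to drive the fragmentation.

3. Step 14. The electron-rich C10=C11 enol ether may be oxidised, or hydrogen-atom transfer may be slow, under the cobalt/silane/O2 radical conditions. Fallback, from 17 back to 18: VO(acac)2 (cat.) and t-BuOOH in CH2Cl2 should epoxidise only the isopropenyl group, directed by the homoallylic C5′ hydroxyl, to give the 7′,8′-epoxide F3 (C7′ epimers). LiEt3BH (THF, 0 °C) should then open it at the CH2 terminus to the tertiary alcohol 18.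

Further compounds
F1 | step 13 | C10 trimethylsilyl enol ether of 15 | C[Si](C)(C)OC1=C(C[C@H]3O[C@@]3(C)C[C@H]4O[C@@H]4C(C)=C)c2cc(Br)c(O[Si](C(C)C)(C(C)C)C(C)C)cc2Oc2cc(O[Si](C(C)C)(C(C)C)C(C)C)ccc21
F2 | step 13 | C5′ trimethylsilyl ether of 17 | Brc1cc2c(cc1O[Si](C(C)C)(C(C)C)C(C)C)Oc1cc(O[Si](C(C)C)(C(C)C)C(C)C)ccc1C1=C2C[C@H]2O[C@@H](C(C)=C)[C@@H](C[C@@]2(C)O1)O[Si](C)(C)C
F0 | step 17 | none | none
F3 | step 14 | 7′,8′-epoxide of 17 (C7′ epimers) | Brc1cc2c(cc1O[Si](C(C)C)(C(C)C)C(C)C)Oc1cc(O[Si](C(C)C)(C(C)C)C(C)C)ccc1C1=C2C[C@H]2O[C@@H](C3(C)CO3)[C@@H](C[C@@]2(C)O1)O
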